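(The data come from a simulation on assumed constants, and the scatter is random.)

What will stand in this flask at 6.0 min, above all how much ended carrier?

in all of them: starting material 1.5 M; initiator 36 mM

| run | reagent | remark | time |
|---|---|---|---|
| Wednesday's | 3 M | the very flask that is asked about, followed so far |  |
| flask | 3.00 M |  | 6.0 min |

Wednesday's run (percent of the starting material charged)

| time / min | target / % | ended carrier / % | starting material / % |
|---|---|---|---|
| 0.417 | 7.0 | 0 | 94.7 |
| 0.833 | 12.4 | 3.2 | 86.4 |
| 1.33 | 17.6 | 1.3 | 79.1 |
| 1.50 | 20.5 | 0.1 | 78.2 |
| 2.00 | 25.6 | 0.8 | 73.1 |
| 2.50 | 30.0 | 0.9 | 67.6 |

(scatter of a reading: 1 percentage point)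

* concentration of target at 6.0 min, in M
* concentration of ended carrier at 6.0 min, in M
* concentration of starting material at 6.0 min, in M
* concentration of by-product at 6.0 min, in M

- percent here means starting material units held: one ended chains B counts as two
- on the list of suspects stand: initiator -> 2 initiating radical; starting material + initiating radical -> capped initiator + first chain carrier; reagent + first chain carrier -> target + second chain carrier; starting material + second chain carrier -> by-product + first chain carrier; first chain carrier -> ended carrier; 2 second chain carrier -> ended chains A; 2 first chain carrier -> ended chains B

1. In the flask: at 2.50 min, target reads 30.0 % and starting material 67.6 %. That target has taken 15.0 % of the reagent charge.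

2. Reckon first chain carrier as used up as fast as it forms (a steady state). Two of its exits count here: with reagent to target, or alone to ended carrier. While reagent stays near its charge, the two products should grow in step.

3. Each reading carries a scatter of 1 percentage point, so the readings are summed. The sums give 0.0557: φ, ended carrier made per target made, a selectivity factor.

4. On arrival: target gained 0.149 /min of the charge early and 0.0950 /min late, slower. My working guess is therefore 0.750 M of target, half the charge, and φ makes that 0.0418 M of ended carrier.

5. Leave the reagent alone: φ was read at this charge.

The forecast gave 0.71 M target, 0.025 M ended carrier, 0.76 M starting material and 0.68 M by-product, on a slowing that “fits the radical supply dying as initiator is used up”. The flask gives 0.781 M, 0.0427 M, 0.669 M and 0.780 M.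

    initiator → 2 initiating radical (k = 0.00349 /s)
    starting material + initiating radical → capped initiator + first chain carrier (k = 73200 /M/s)
    reagent + first chain carrier → target + second chain carrier (k = 2680 /M/s)
    starting material + second chain carrier → by-product + first chain carrier (k = 57700 /M/s)
    first chain carrier → ended carrier (k = 380 /s)
    2 second chain carrier → ended chains A (k = 1.20 × 10⁹ /M/s)
    2 first chain carrier → ended chains B (k = 9.80 × 10⁷ /M/s)

φ times that target gives 0.0435 M of ended carrier. The flask's own ratio, 0.0547, is more than 0.0473, the rate of ending over the rate of meeting reagent at the full charge. It is less than 0.0639, the same comparison with 74 % of the reagent left.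

In the neighbour flask charged with 0.60 M of starting material, φ turns 0.549 M of target into 0.0306 M of ended carrier. The computed neighbour flask holds 0.0286 M.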